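The target in the ash run climbs by 0.0415 min⁻¹ of the charge, faster than the 0.0321 min⁻¹ of the alder run, each line drawn from the first reading that shows target to the last reading. Here is what stands on the bench and what I want to know.

| setting | alder | ash | flask |
|---|---|---|---|
| substrate | 0.50 M | 0.50 M | 0.50 M |
| gas | 71 mM (held) | 71 mM (held) | 71 mM (held) |
| free catalyst | 7 mM | 11 mM | 5.0 mM |
| remark | run made earlier | run made earlier |  |
| time |  |  | 5.0 min |

| run | time / min | target / % | substrate / % |
|---|---|---|---|
| alder | 0.667 | 0.9 | 96.8 |
| alder | 1.33 | 3.3 | 96.4 |
| alder | 2.00 | 6.6 | 94.9 |
| alder | 2.50 | 5.0 | 92.6 |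
| alder | 3.00 | 8.4 | 90.5 |
| ash | 0.250 | 0 | 98.5 |
| ash | 0.833 | 0.8 | 95.5 |
| ash | 1.33 | 2.7 | 96.3 |
| ash | 2.00 | 6.0 | 92.8 |
| ash | 3.00 | 9.8 | 89.8 |

(scatter of a reading: 1 percentage point)

- at the start none of the gas is in solution

- winter: doubling the saturation concentration of gas, all else as stated
- dusk: doubling the transfer coefficient of the gas, all else as stated
- summer: doubling the amount of free catalyst, all else as stated

1. how much target there is at 5.0 min, in percent of the substrate charged
2. the change that raises the amount of target at 5.0 min, in percent of the substrate charged most ("none" if none brings more than 2 percentage points) (winter / dusk / summer / none)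
3. amount of target at 5.0 min, in percent of the substrate charged, after winter

At the last readings the substrate still stands at 90.5% in alder and 89.8% in ash, so over so short a stretch I take each climb as constant, a pseudo-zero-order stretch. The climb of ash is 1.29 times that of alder, smaller than the 1.57 times that ash holds of alder's free catalyst. The power to which the catalyst ratio must be raised to give the climb ratio is 0.567. With a scatter of 1 percentage point on each reading, that power is a rough reading. The flask has 0.714 of the free catalyst of alder, so scaling by that power gives 0.0266 min⁻¹, and I take this as my estimate of the flask's climb, the fraction of the charge that becomes target per minute once target has begun to appear. Run back to zero target, the two lines give a mean lag of 0.514 min. Climbing from the end of that lag until 5.0 min, the flask reaches 11.9% by my reckoning.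

The forecast says 14%, names winter as the best change and gives 27% after it, holding that “gas supply probably limits much of the rate”. My figure is lower than its 14%.

The flask gives 11.4%, and winter, the best change, gives 19.5%, less than the forecast's 27%.

substrate + free catalyst → catalyst intermediate A (k = 0.950 M⁻¹ s⁻¹); catalyst intermediate A ⇌ catalyst intermediate B (K = 0.520, k = 0.556 s⁻¹); reagent + catalyst intermediate B ⇌ catalyst intermediate C (K = 1120 M⁻¹, k = 7.95 M⁻¹ s⁻¹); catalyst intermediate C → catalyst intermediate D (k = 20.4 s⁻¹); catalyst intermediate D → free catalyst + target (k = 0.561 s⁻¹); gas ⇌ reagent, rate k6*(csat - [reagent]) (kL = 0.00522 s⁻¹) Starting from the 4.55% the flask holds at 2.50 min, the climb of 0.0266 min⁻¹ reaches 11.2% at 5.0 min. Carried on from 11.4% at that same climb, the same flask read at 20 min comes to 51.3%, and that neighbour holds 53.7%.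

(The numbers in the tables are simulated for an exercise, and the scatter is random.)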